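**Plan**

1. Retrosynthetic cuts, in order: the seven phenol protecting groups; the C(=O)–CH=CH unit on the central resorcinol ring (carbonylative Heck reaction of an aryl bromide); the bond between the ketone carbonyl and the prenylated ring (aryl Grignard reagent on a Weinreb amide); the cyclohexene ring bond between the carbon α to that carbonyl and the carbon bearing the 2,4-dihydroxyphenyl ring; the bond from the resorcinol-bearing ring carbon to the alkene CH; the ring CH2–CH(aryl) bond.
2. Forward: coumarin 5 and (Z)-alkenylboronate 18 are joined by rhodium-catalysed conjugate addition, the cyclohexene ring is closed on the resulting dihydrocoumarin, the lactone is opened and turned into the aryl ketone, and the chalcone arm is attached last.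
3. Enabling feature: the 4-hydroxyl of the 2,4-dihydroxyphenyl ring is para to the benzylic ring carbon, so that carbon can become the exocyclic carbon of a para-quinone methide. The other carbon of the bond is α to a C=O, which is carried as the carbonyl of a six-membered aryl lactone closed onto an ortho oxygen of the neighbouring resorcinol ring.
4. Helpers: a p-tolylsulfonyl group on the benzylic carbon (first makes it a carbanion for the CH2–CH bond, then leaves as sulfinate) and the lactone ring (temporary ring, opened in step 15).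
5. Stereochemistry: the resorcinol-bearing carbon comes from the (R)-SEGPHOS/rhodium addition; the other two centres arise in the ring closure (cis ring fusion enforced by the lactone, aryl group trans through a pseudo-equatorial quinone methide); the (Z)-alkene comes from anti-carbomagnesiation of propargyl alcohol.

Key step: step 14

Remark: the target is taken exactly as drawn, with the benzoyl ring carrying hydroxyls at C3 and C5 and the prenyl group at C4.
Remark: 17 and 18 are racemic and 19 and 20 are pairs of epimers at the sulfonyl-bearing carbon; this carbon becomes trigonal in step 14, so its configuration is immaterial.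

**Fragment A: coumarin**

Step 1
Reactants: 1 2,6-dihydroxybenzaldehyde
Product: 3 5-hydroxy-2H-chromen-2-one, via cinnamate ester 2 (not isolated)
Conditions: Ph3P=CHCO2Et, PhNEt2, 200 °C
Reagents that add atoms: ethyl (triphenylphosphoranylidene)acetate, CCOC(=O)C=P(c1ccccc1)(c1ccccc1)c1ccccc1
Why: Wittig olefination of the salicylaldehyde followed by thermal E/Z isomerization and lactonization (classical coumarin synthesis); the two hydroxyls of 1 are equivalent, so only one coumarin can form.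

Step 2
Reactants: 3 5-hydroxy-2H-chromen-2-one
Product: 4 8-bromo-5-hydroxy-2H-chromen-2-one
Conditions: NBS, MeCN, 0 °C
Reagents that add atoms: N-bromosuccinimide, O=C1CCC(=O)N1Br
Why: Electrophilic aromatic bromination of the phenol ring, expected para to the free hydroxyl (C8); a 6-bromo isomer, if formed and carried on, would converge with the route at 25, where both resorcinol oxygens carry the same group.

Step 3
Reactants: 4 8-bromo-5-hydroxy-2H-chromen-2-one
Product: 5 8-bromo-5-(methoxymethoxy)-2H-chromen-2-one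
Conditions: MOMCl, i-Pr2NEt, CH2Cl2, 0 °C to rt
Reagents that add atoms: chloromethyl methyl ether, COCCl
Why: Williamson-type O-alkylation of the acidic phenol; the ether keeps the coumarin electrophilic for step 12.

**Fragment B: (Z)-alkenylboronate**

Step 4
Reactants: 6 2,4-dihydroxybenzaldehyde
Product: 7 2-hydroxy-4-{[tri(propan-2-yl)silyl]oxy}benzaldehyde
Conditions: TIPSCl, imidazole, CH2Cl2, 0 °C
Reagents that add atoms: chlorotri(propan-2-yl)silane, CC(C)[Si](Cl)(C(C)C)C(C)C
Why: Selective silylation of the 4-hydroxyl, because the 2-hydroxyl is hydrogen-bonded to the aldehyde and less nucleophilic.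

Step 5
Reactants: 7 2-hydroxy-4-{[tri(propan-2-yl)silyl]oxy}benzaldehyde
Product: 8 2-(methoxymethoxy)-4-{[tri(propan-2-yl)silyl]oxy}benzaldehyde
Conditions: MOMCl, i-Pr2NEt, CH2Cl2, 40 °C
Reagents that add atoms: chloromethyl methyl ether, COCCl
Why: O-alkylation of the remaining chelated phenol, which leaves the two ring oxygens differentiated (only the para oxygen is fluoride-labile).

Step 6
Reactants: 8 2-(methoxymethoxy)-4-{[tri(propan-2-yl)silyl]oxy}benzaldehyde
Product: 9 [2-(methoxymethoxy)-4-{[tri(propan-2-yl)silyl]oxy}phenyl]methanol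
Conditions: NaBH4, MeOH/THF, 0 °C
Reagents that add atoms: none
Why: Borohydride reduction of the aryl aldehyde; silyl and MOM ethers are inert.

Step 7
Reactants: 9 [2-(methoxymethoxy)-4-{[tri(propan-2-yl)silyl]oxy}phenyl]methanol
Product: 11 2-(methoxymethoxy)-1-[(4-methylbenzenesulfonyl)methyl]-4-{[tri(propan-2-yl)silyl]oxy}benzene, via benzylic chloride 10 (not isolated)
Conditions: MsCl, Et3N, CH2Cl2, −20 °C; then TolSO2Na, DMF, 0 °C to rt
Reagents that add atoms: sodium 4-methylbenzenesulfinate, [Na+].Cc1ccc(cc1)S(=O)[O-]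
Why: The electron-rich benzylic mesylate collapses to the chloride, which undergoes S-alkylation of the sulfinate (SN2) to give the benzylic sulfone.

Step 8
Reactants: 12 prop-2-yn-1-ol
Product: 14 (2Z)-3-iodo-2-methylprop-2-en-1-ol, via alkenylmagnesium alkoxide 13 (not isolated)
Conditions: MeMgBr (2.5 equiv), CuI (10 mol %), THF, −20 °C to rt; then I2, −78 to 0 °C
Reagents that add atoms: methylmagnesium bromide, C[Mg]Br; iodine, II
Why: Alkoxide-directed anti-carbomagnesiation of the propargylic alcohol gives a five-membered magnesium chelate, and iodinolysis with retention fixes iodine cis to the CH2O group (Z).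

Step 9
Reactants: 14 (2Z)-3-iodo-2-methylprop-2-en-1-ol
Product: 15 (1Z)-3-bromo-1-iodo-2-methylprop-1-ene
Conditions: CBr4, PPh3, CH2Cl2, 0 °C
Reagents that add atoms: tetrabromomethane, BrC(Br)(Br)Br
Why: Appel bromination of the primary allylic alcohol; the alkene geometry is untouched.

Step 10
Reactants: 11 2-(methoxymethoxy)-1-[(4-methylbenzenesulfonyl)methyl]-4-{[tri(propan-2-yl)silyl]oxy}benzene; 15 (1Z)-3-bromo-1-iodo-2-methylprop-1-ene
Product: 17 1-[(3Z)-4-iodo-3-methyl-1-(4-methylbenzenesulfonyl)but-3-en-1-yl]-2-(methoxymethoxy)-4-{[tri(propan-2-yl)silyl]oxy}benzene (racemic), via lithiated sulfone 16 (not isolated)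
Conditions: n-BuLi, THF, −78 °C; then 15, −78 to −40 °C
Reagents that add atoms: none
Why: SN2 alkylation of the α-sulfonyl benzylic carbanion by the allylic bromide forms the CH2–CH(aryl) bond; the alkenyl iodide does not react.

Step 11
Reactants: 17 1-[(3Z)-4-iodo-3-methyl-1-(4-methylbenzenesulfonyl)but-3-en-1-yl]-2-(methoxymethoxy)-4-{[tri(propan-2-yl)silyl]oxy}benzene
Product: 18 2-[(1Z)-4-[2-(methoxymethoxy)-4-{[tri(propan-2-yl)silyl]oxy}phenyl]-2-methyl-4-(4-methylbenzenesulfonyl)but-1-en-1-yl]-4,4,5,5-tetramethyl-1,3,2-dioxaborolane (racemic)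
Conditions: B2pin2, PdCl2(PPh3)2 (3 mol %), PPh3, KOPh, toluene, 50 °C
Reagents that add atoms: bis(pinacolato)diboron, CC1(C)OB(OC1(C)C)B1OC(C)(C)C(C)(C)O1
Why: Miyaura borylation of the alkenyl iodide, which proceeds with retention of the double-bond geometry.

**Union and ring closure**

Step 12
Reactants: 5 8-bromo-5-(methoxymethoxy)-2H-chromen-2-one; 18 the (Z)-alkenylboronate
Product: 19 (4R)-8-bromo-5-(methoxymethoxy)-4-[(1Z)-4-[2-(methoxymethoxy)-4-{[tri(propan-2-yl)silyl]oxy}phenyl]-2-methyl-4-(4-methylbenzenesulfonyl)but-1-en-1-yl]-3,4-dihydro-2H-chromen-2-one (both epimers at the sulfonyl-bearing carbon)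
Conditions: [RhCl(C2H4)2]2 (2.5 mol %), (R)-SEGPHOS (5.5 mol %), K3PO4 (1 equiv), 1,4-dioxane/H2O 10:1, 50 °C; then AcOH
Reagents that add atoms: none
Why: Rhodium-catalysed asymmetric 1,4-addition (Hayashi–Miyaura reaction) of the alkenylboronate to the coumarin, in which the face of C4 is chosen by (R)-SEGPHOS, the ligand enantiomer that gives (R)-4-substituted chroman-2-ones with arylboron reagents (the alkenyl group takes the same CIP rank), and the alkenyl geometry is retained.

Step 13
Reactants: 19 the silyl ether above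
Product: 20 (4R)-8-bromo-4-[(1Z)-4-[4-hydroxy-2-(methoxymethoxy)phenyl]-2-methyl-4-(4-methylbenzenesulfonyl)but-1-en-1-yl]-5-(methoxymethoxy)-3,4-dihydro-2H-chromen-2-one (both epimers at the sulfonyl-bearing carbon)
Conditions: n-Bu4NF, AcOH (1:1), THF, 0 °C
Reagents that add atoms: none
Why: Buffered fluoride cleavage of the aryl silyl ether; the acetic acid keeps the phenol protonated so that the sulfinate is not expelled prematurely.

Step 14
Reactants: 20 the phenol sulfone above
Product: 23 (6aR,7S,10aS)-4-bromo-7-[4-hydroxy-2-(methoxymethoxy)phenyl]-1-(methoxymethoxy)-9-methyl-6a,7,8,10a-tetrahydro-6H-benzo[c]chromen-6-one, via dipotassium salt 21 (not isolated), via quinone methide enolate 22 (not isolated)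
Conditions: KN(SiMe3)2 (2.05 equiv), THF, −78 °C; then −78 to −20 °C; AcOH, −78 °C
Reagents that add atoms: none
Why: The first equivalent of base gives the phenoxide and the second the lactone enolate (21); on warming, the phenoxide expels p-toluenesulfinate in a 1,6-elimination to give the para-quinone methide 22, and the enolate carbon adds to its exocyclic carbon (intramolecular 1,6-conjugate addition), which rearomatizes the resorcinol ring. The closest known reaction type is the Michael addition of ester and lactone enolates to quinone methides released in situ from hydroxybenzyl sulfones. The cyclohexene ring closes in the 6-(enolexo)-exo-trig mode, with the (Z)-alkene holding the two termini together. The carbon α to the lactone carbonyl (C6a) is controlled by the lactone ring: the four-atom tether can reach the flat enolate only from the face that carries the C10a–C10 bond, so the ring fusion should be cis (carbonyl cis to the resorcinol ring). The benzylic carbon (C7) is controlled by a half-chair transition state in which the quinone methide ring lies pseudo-equatorial and points away from the benzo-fused lactone, which places the aryl group trans to the carbonyl. The step needs C–C bond formation to outrun proton transfer (deprotonation at the sulfonyl-bearing carbon or at the allylic CH2 next to the quinone methide); this is secured by forming the enolate at −78 °C before the quinone methide appears, by using no excess base, and by the phenoxide, which lowers the acidity of the sulfonyl-bearing C–H.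

Step 15
Reactants: 23 the cis-fused lactone above
Product: 24 (1R,2S,6S)-2-[3-bromo-2-hydroxy-6-(methoxymethoxy)phenyl]-6-[4-hydroxy-2-(methoxymethoxy)phenyl]-N-methoxy-N,4-dimethylcyclohex-3-ene-1-carboxamide
Conditions: MeNH(OMe)·HCl, AlMe3, CH2Cl2, 0 °C to rt; aq. Rochelle salt
Reagents that add atoms: N,O-dimethylhydroxylamine hydrochloride, CNOC.Cl
Why: Weinreb aminolysis of the aryl lactone by the aluminium amide opens the temporary ring under non-basic conditions, so the α-stereocentre should be retained, and frees the resorcinol oxygen that the target needs.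

Step 16
Reactants: 24 the diphenol Weinreb amide above
Product: 25 (1R,2S,6S)-2-[3-bromo-2,6-bis(methoxymethoxy)phenyl]-6-[2,4-bis(methoxymethoxy)phenyl]-N-methoxy-N,4-dimethylcyclohex-3-ene-1-carboxamide
Conditions: MOMCl (excess), i-Pr2NEt, CH2Cl2, 0 to 40 °C
Reagents that add atoms: chloromethyl methyl ether, COCCl
Why: O-alkylation of both phenols with a weak amine base, which blocks relactonization and removes acidic protons before the Grignard step without touching the α-centre.

**Fragment C: prenylated aryl bromide**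

Step 17
Reactants: 26 5-bromobenzene-1,3-diol
Product: 27 1-bromo-3,5-bis(methoxymethoxy)benzene
Conditions: MOMCl, i-Pr2NEt, CH2Cl2, 0 °C to rt
Reagents that add atoms: chloromethyl methyl ether, COCCl
Why: Double O-alkylation; the MOM ethers also serve as directing groups in step 18.

Step 18
Reactants: 27 1-bromo-3,5-bis(methoxymethoxy)benzene
Product: 29 5-bromo-1,3-bis(methoxymethoxy)-2-(3-methylbut-2-en-1-yl)benzene, via aryllithium 28 (not isolated)
Conditions: LiN(i-Pr)2, THF, −78 °C; CuBr·SMe2 (10 mol %), prenyl bromide, −78 to 0 °C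
Reagents that add atoms: 1-bromo-3-methylbut-2-ene, CC(C)=CCBr
Why: Directed ortho-metalation at the position flanked by both MOM ethers with an amide base, which cannot undergo bromine–lithium exchange, followed by SN2 alkylation with prenyl bromide.

**Endgame**

Step 19
Reactants: 29 5-bromo-1,3-bis(methoxymethoxy)-2-(3-methylbut-2-en-1-yl)benzene; 25 the Weinreb amide
Product: 31 [(1R,2S,6S)-2-[3-bromo-2,6-bis(methoxymethoxy)phenyl]-6-[2,4-bis(methoxymethoxy)phenyl]-4-methylcyclohex-3-en-1-yl][3,5-bis(methoxymethoxy)-4-(3-methylbut-2-en-1-yl)phenyl]methanone, via arylmagnesium bromide 30 (not isolated)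
Conditions: Mg, LiCl, THF, rt; then 25, 0 °C to rt; aq. NH4Cl
Reagents that add atoms: none
Why: Weinreb ketone synthesis, in which the chelated tetrahedral intermediate prevents over-addition; a Grignard reagent is chosen over an aryllithium so that the aryl bromide of 25 does not undergo halogen–metal exchange.

Step 20
Reactants: 31 the bromo ketone above; 32 4-ethenylphenyl acetate
Product: 33 4-[(1E)-3-{3-[(1S,5S,6R)-6-[3,5-bis(methoxymethoxy)-4-(3-methylbut-2-en-1-yl)benzoyl]-5-[2,4-bis(methoxymethoxy)phenyl]-3-methylcyclohex-2-en-1-yl]-2,4-bis(methoxymethoxy)phenyl}-3-oxoprop-1-en-1-yl]phenyl acetate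
Conditions: Pd(OAc)2 (5 mol %), n-BuP(1-adamantyl)2 (10 mol %), CO (10 bar), NEt3, 1,4-dioxane, 100 °C
Reagents that add atoms: carbon monoxide, [C-]#[O+]
Why: Carbonylative Heck reaction: oxidative addition into the aryl bromide, CO insertion to the aroylpalladium species, insertion of the styrene and β-hydride elimination should give the (E)-chalcone; the trisubstituted ring alkene and the prenyl group are too hindered to insert.

Step 21
Reactants: 33 the protected chalcone above
Product: 34 (2E)-1-{3-[(1S,5S,6R)-6-[3,5-dihydroxy-4-(3-methylbut-2-en-1-yl)benzoyl]-5-(2,4-dihydroxyphenyl)-3-methylcyclohex-2-en-1-yl]-2,4-dihydroxyphenyl}-3-(4-hydroxyphenyl)prop-2-en-1-one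
Conditions: HCl (3 M aq)/MeOH 1:4, 40 °C
Reagents that add atoms: none
Why: Acid-catalysed acetal exchange removes the six MOM ethers and methanolysis removes the acetate, under the dilute-acid conditions used for prenylated 2,4-dihydroxyphenyl chalcones so that the prenyl group and the ring alkene should survive.

**Compound list**

1 | 2,6-dihydroxybenzaldehyde | O=Cc1c(O)cccc1O | starting material
2 | ethyl 3-(2,6-dihydroxyphenyl)prop-2-enoate (E/Z mixture; the Z isomer lactonizes) | CCOC(=O)C=Cc1c(O)cccc1O | intermediate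
3 | 5-hydroxy-2H-chromen-2-one | O=c1ccc2c(O)cccc2o1 | intermediate
4 | 8-bromo-5-hydroxy-2H-chromen-2-one | O=c1ccc2c(O)ccc(Br)c2o1 | intermediate
5 | 8-bromo-5-(methoxymethoxy)-2H-chromen-2-one | COCOc1ccc(Br)c2oc(=O)ccc12 | intermediate
6 | 2,4-dihydroxybenzaldehyde | O=Cc1ccc(O)cc1O | starting material
7 | 2-hydroxy-4-{[tri(propan-2-yl)silyl]oxy}benzaldehyde | CC(C)[Si](Oc1ccc(C=O)c(O)c1)(C(C)C)C(C)C | intermediate
8 | 2-(methoxymethoxy)-4-{[tri(propan-2-yl)silyl]oxy}benzaldehyde | COCOc1cc(O[Si](C(C)C)(C(C)C)C(C)C)ccc1C=O | intermediate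
9 | [2-(methoxymethoxy)-4-{[tri(propan-2-yl)silyl]oxy}phenyl]methanol | COCOc1cc(O[Si](C(C)C)(C(C)C)C(C)C)ccc1CO | intermediate
10 | 1-(chloromethyl)-2-(methoxymethoxy)-4-{[tri(propan-2-yl)silyl]oxy}benzene | COCOc1cc(O[Si](C(C)C)(C(C)C)C(C)C)ccc1CCl | intermediate
11 | 2-(methoxymethoxy)-1-[(4-methylbenzenesulfonyl)methyl]-4-{[tri(propan-2-yl)silyl]oxy}benzene | COCOc1cc(O[Si](C(C)C)(C(C)C)C(C)C)ccc1CS(=O)(=O)c1ccc(C)cc1 | intermediate
12 | prop-2-yn-1-ol | C#CCO | starting material
13 | bromomagnesium (2Z)-3-(bromomagnesio)-2-methylprop-2-en-1-olate | C/C(CO[Mg]Br)=C/[Mg]Br | intermediate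
14 | (2Z)-3-iodo-2-methylprop-2-en-1-ol | OC/C(C)=C\I | intermediate
15 | (1Z)-3-bromo-1-iodo-2-methylprop-1-ene | BrC/C(C)=C\I | intermediate
16 | [2-(methoxymethoxy)-4-{[tri(propan-2-yl)silyl]oxy}phenyl](4-methylbenzenesulfonyl)methyllithium | COCOc1cc(O[Si](C(C)C)(C(C)C)C(C)C)ccc1C([Li])S(=O)(=O)c1ccc(C)cc1 | intermediate
17 | 1-[(3Z)-4-iodo-3-methyl-1-(4-methylbenzenesulfonyl)but-3-en-1-yl]-2-(methoxymethoxy)-4-{[tri(propan-2-yl)silyl]oxy}benzene (racemic) | COCOc1cc(O[Si](C(C)C)(C(C)C)C(C)C)ccc1C(C/C(C)=C\I)S(=O)(=O)c1ccc(C)cc1 | intermediate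
18 | 2-[(1Z)-4-[2-(methoxymethoxy)-4-{[tri(propan-2-yl)silyl]oxy}phenyl]-2-methyl-4-(4-methylbenzenesulfonyl)but-1-en-1-yl]-4,4,5,5-tetramethyl-1,3,2-dioxaborolane (racemic) | COCOc1cc(O[Si](C(C)C)(C(C)C)C(C)C)ccc1C(C/C(C)=C\B1OC(C)(C)C(C)(C)O1)S(=O)(=O)c1ccc(C)cc1 | intermediate
19 | (4R)-8-bromo-5-(methoxymethoxy)-4-[(1Z)-4-[2-(methoxymethoxy)-4-{[tri(propan-2-yl)silyl]oxy}phenyl]-2-methyl-4-(4-methylbenzenesulfonyl)but-1-en-1-yl]-3,4-dihydro-2H-chromen-2-one (both epimers at the sulfonyl-bearing carbon) | COCOc1ccc(Br)c2OC(=O)C[C@H](/C=C(C)\CC(c3ccc(O[Si](C(C)C)(C(C)C)C(C)C)cc3OCOC)S(=O)(=O)c3ccc(C)cc3)c12 | intermediate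
20 | (4R)-8-bromo-4-[(1Z)-4-[4-hydroxy-2-(methoxymethoxy)phenyl]-2-methyl-4-(4-methylbenzenesulfonyl)but-1-en-1-yl]-5-(methoxymethoxy)-3,4-dihydro-2H-chromen-2-one (both epimers at the sulfonyl-bearing carbon) | COCOc1ccc(Br)c2OC(=O)C[C@H](/C=C(C)\CC(c3ccc(O)cc3OCOC)S(=O)(=O)c3ccc(C)cc3)c12 | intermediate
21 | dipotassium salt of 20 (phenoxide and lactone enolate) | COCOc1ccc(Br)c2OC([O-])=C[C@H](/C=C(C)\CC(c3ccc([O-])cc3OCOC)S(=O)(=O)c3ccc(C)cc3)c12.[K+].[K+] | intermediate
22 | potassium lactone enolate carrying the para-quinone methide, 4-[(1Z)-2-methyl-4-[2-(methoxymethoxy)-4-oxocyclohexa-2,5-dien-1-ylidene]but-1-en-1-yl] side chain | COCOc1ccc(Br)c2OC([O-])=C[C@H](/C=C(C)\CC=C3C=CC(=O)C=C3OCOC)c12.[K+] | intermediate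
23 | (6aR,7S,10aS)-4-bromo-7-[4-hydroxy-2-(methoxymethoxy)phenyl]-1-(methoxymethoxy)-9-methyl-6a,7,8,10a-tetrahydro-6H-benzo[c]chromen-6-one | O=C1Oc2c(Br)ccc(OCOC)c2[C@H]2C=C(C)C[C@H](c3ccc(O)cc3OCOC)[C@@H]12 | intermediate
24 | (1R,2S,6S)-2-[3-bromo-2-hydroxy-6-(methoxymethoxy)phenyl]-6-[4-hydroxy-2-(methoxymethoxy)phenyl]-N-methoxy-N,4-dimethylcyclohex-3-ene-1-carboxamide | CON(C)C(=O)[C@H]1[C@@H](c2c(OCOC)ccc(Br)c2O)C=C(C)C[C@@H]1c1ccc(O)cc1OCOC | intermediate
25 | (1R,2S,6S)-2-[3-bromo-2,6-bis(methoxymethoxy)phenyl]-6-[2,4-bis(methoxymethoxy)phenyl]-N-methoxy-N,4-dimethylcyclohex-3-ene-1-carboxamide | CON(C)C(=O)[C@H]1[C@@H](c2c(OCOC)ccc(Br)c2OCOC)C=C(C)C[C@@H]1c1ccc(OCOC)cc1OCOC | intermediate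
26 | 5-bromobenzene-1,3-diol | Oc1cc(O)cc(Br)c1 | starting material
27 | 1-bromo-3,5-bis(methoxymethoxy)benzene | COCOc1cc(Br)cc(OCOC)c1 | intermediate
28 | [4-bromo-2,6-bis(methoxymethoxy)phenyl]lithium | COCOc1cc(Br)cc(OCOC)c1[Li] | intermediate
29 | 5-bromo-1,3-bis(methoxymethoxy)-2-(3-methylbut-2-en-1-yl)benzene | COCOc1cc(Br)cc(OCOC)c1CC=C(C)C | intermediate
30 | [3,5-bis(methoxymethoxy)-4-(3-methylbut-2-en-1-yl)phenyl]magnesium bromide | COCOc1cc([Mg]Br)cc(OCOC)c1CC=C(C)C | intermediate
31 | [(1R,2S,6S)-2-[3-bromo-2,6-bis(methoxymethoxy)phenyl]-6-[2,4-bis(methoxymethoxy)phenyl]-4-methylcyclohex-3-en-1-yl][3,5-bis(methoxymethoxy)-4-(3-methylbut-2-en-1-yl)phenyl]methanone | CC(C)=CCc1c(OCOC)cc(C(=O)[C@H]2[C@@H](c3c(OCOC)ccc(Br)c3OCOC)C=C(C)C[C@@H]2c2ccc(OCOC)cc2OCOC)cc1OCOC | intermediate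
32 | 4-ethenylphenyl acetate | CC(=O)Oc1ccc(C=C)cc1 | starting material
33 | 4-[(1E)-3-{3-[(1S,5S,6R)-6-[3,5-bis(methoxymethoxy)-4-(3-methylbut-2-en-1-yl)benzoyl]-5-[2,4-bis(methoxymethoxy)phenyl]-3-methylcyclohex-2-en-1-yl]-2,4-bis(methoxymethoxy)phenyl}-3-oxoprop-1-en-1-yl]phenyl acetate | CC(C)=CCc1c(OCOC)cc(C(=O)[C@H]2[C@@H](c3c(OCOC)ccc(C(=O)/C=C/c4ccc(OC(C)=O)cc4)c3OCOC)C=C(C)C[C@@H]2c2ccc(OCOC)cc2OCOC)cc1OCOC | intermediate
34 | (2E)-1-{3-[(1S,5S,6R)-6-[3,5-dihydroxy-4-(3-methylbut-2-en-1-yl)benzoyl]-5-(2,4-dihydroxyphenyl)-3-methylcyclohex-2-en-1-yl]-2,4-dihydroxyphenyl}-3-(4-hydroxyphenyl)prop-2-en-1-one | CC(C)=CCc1c(O)cc(C(=O)[C@H]2[C@@H](c3c(O)ccc(C(=O)/C=C/c4ccc(O)cc4)c3O)C=C(C)C[C@@H]2c2ccc(O)cc2O)cc1O | target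

**Count and risks**

Total step count: 21. Longest linear sequence: 14 steps (6 → 7 → 8 → 9 → 11 → 17 → 18 → 19 → 20 → 23 → 24 → 25 → 31 → 33 → 34, that is steps 4, 5, 6, 7, 10, 11, 12, 13, 14, 15, 16, 19, 20 and 21).

The three steps most likely to fail:

Step 14. Proton transfer may outrun C–C bond formation under the strongly basic conditions: deprotonation at the sulfonyl-bearing carbon, tautomerization of the quinone methide to a dienyl phenol through loss of an allylic proton, or fragmentation of the aryl lactone enolate to a ketene. The fallback sets out from 19 and comes back at 23. Treatment of 19 with LiN(SiMe3)2 and Me3SiCl (internal quench, THF, −78 °C) should give the O-trimethylsilyl ketene acetal (4S)-8-bromo-5-(methoxymethoxy)-4-[(1Z)-4-[2-(methoxymethoxy)-4-{[tri(propan-2-yl)silyl]oxy}phenyl]-2-methyl-4-(4-methylbenzenesulfonyl)but-1-en-1-yl]-2-[(trimethylsilyl)oxy]-4H-chromene F1. Anhydrous fluoride, (Me2N)3S+ Me3SiF2− (2.2 equiv, THF, −78 to −20 °C, then AcOH), would then unmask the enolate and the phenoxide at the same moment, so that no free strong base is present while the quinone methide exists. This fluoride-triggered Mukaiyama–Michael closure passes through the same enolate anion as 22 and the same lactone-controlled transition state.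

Step 12. Insertion of the alkenylrhodium species into the weakly electrophilic coumarin, hindered by the peri MOM ether, may be slower than protodeboronation of 18, or facial discrimination may be poor. The fallback sets out from 1 and comes back at 19, and activates the acceptor with a removable ester. Knoevenagel condensation of 1 with diallyl malonate (piperidine, AcOH, EtOH, reflux) would give bis(prop-2-en-1-yl) 2-[(2,6-dihydroxyphenyl)methylidene]propanedioate F2, which lactonizes in the flask to prop-2-en-1-yl 5-hydroxy-2-oxo-2H-chromene-3-carboxylate F3. Bromination as in step 2 would give prop-2-en-1-yl 8-bromo-5-hydroxy-2-oxo-2H-chromene-3-carboxylate F4, and MOM protection as in step 3 would give prop-2-en-1-yl 8-bromo-5-(methoxymethoxy)-2-oxo-2H-chromene-3-carboxylate F5. This doubly activated acceptor should take up 18 under the rhodium/(R)-SEGPHOS conditions at room temperature to give prop-2-en-1-yl (4S)-8-bromo-5-(methoxymethoxy)-4-[(1Z)-4-[2-(methoxymethoxy)-4-{[tri(propan-2-yl)silyl]oxy}phenyl]-2-methyl-4-(4-methylbenzenesulfonyl)but-1-en-1-yl]-2-oxo-3,4-dihydro-2H-chromene-3-carboxylate F6. Deallylation and decarboxylation with Pd(PPh3)4, HCO2H and Et3N in THF would then give 19.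

Step 20. Oxidative addition into the electron-rich, ortho-substituted aryl bromide may be slow, and direct Heck coupling without CO uptake or thermal degradation at 100 °C may compete. The fallback sets out from 31 and comes back at 34, building the enone by condensation instead. Stille coupling of 31 with tributyl(1-ethoxyvinyl)stannane (Pd(PPh3)4, toluene, 100 °C) would give the enol ether {(1R,2S,6S)-2-[3-(1-ethoxyethenyl)-2,6-bis(methoxymethoxy)phenyl]-6-[2,4-bis(methoxymethoxy)phenyl]-4-methylcyclohex-3-en-1-yl}[3,5-bis(methoxymethoxy)-4-(3-methylbut-2-en-1-yl)phenyl]methanone F7. Brief hydrolysis (oxalic acid on wet silica, CH2Cl2) would give the methyl ketone 1-{3-[(1S,5S,6R)-6-[3,5-bis(methoxymethoxy)-4-(3-methylbut-2-en-1-yl)benzoyl]-5-[2,4-bis(methoxymethoxy)phenyl]-3-methylcyclohex-2-en-1-yl]-2,4-bis(methoxymethoxy)phenyl}ethan-1-one F8. Claisen–Schmidt condensation with 4-(methoxymethoxy)benzaldehyde (Ba(OH)2, MeOH, 40 °C) would give the heptakis-MOM chalcone (2E)-1-{3-[(1S,5S,6R)-6-[3,5-bis(methoxymethoxy)-4-(3-methylbut-2-en-1-yl)benzoyl]-5-[2,4-bis(methoxymethoxy)phenyl]-3-methylcyclohex-2-en-1-yl]-2,4-bis(methoxymethoxy)phenyl}-3-[4-(methoxymethoxy)phenyl]prop-2-en-1-one F9, which is deprotected under the conditions of step 21 to give 34.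

**Further compounds**

F1 | step 14 | (4S)-8-bromo-5-(methoxymethoxy)-4-[(1Z)-4-[2-(methoxymethoxy)-4-{[tri(propan-2-yl)silyl]oxy}phenyl]-2-methyl-4-(4-methylbenzenesulfonyl)but-1-en-1-yl]-2-[(trimethylsilyl)oxy]-4H-chromene | COCOc1ccc(Br)c2OC(O[Si](C)(C)C)=C[C@H](/C=C(C)\CC(c3ccc(O[Si](C(C)C)(C(C)C)C(C)C)cc3OCOC)S(=O)(=O)c3ccc(C)cc3)c12
F2 | step 12 | bis(prop-2-en-1-yl) 2-[(2,6-dihydroxyphenyl)methylidene]propanedioate | C=CCOC(=O)C(=Cc1c(O)cccc1O)C(=O)OCC=C
F3 | step 12 | prop-2-en-1-yl 5-hydroxy-2-oxo-2H-chromene-3-carboxylate | C=CCOC(=O)c1cc2c(O)cccc2oc1=O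
F4 | step 12 | prop-2-en-1-yl 8-bromo-5-hydroxy-2-oxo-2H-chromene-3-carboxylate | C=CCOC(=O)c1cc2c(O)ccc(Br)c2oc1=O
F5 | step 12 | prop-2-en-1-yl 8-bromo-5-(methoxymethoxy)-2-oxo-2H-chromene-3-carboxylate | C=CCOC(=O)c1cc2c(OCOC)ccc(Br)c2oc1=O
F6 | step 12 | prop-2-en-1-yl (4S)-8-bromo-5-(methoxymethoxy)-4-[(1Z)-4-[2-(methoxymethoxy)-4-{[tri(propan-2-yl)silyl]oxy}phenyl]-2-methyl-4-(4-methylbenzenesulfonyl)but-1-en-1-yl]-2-oxo-3,4-dihydro-2H-chromene-3-carboxylate (epimers at C3 and at the sulfonyl-bearing carbon) | C=CCOC(=O)C1C(=O)Oc2c(Br)ccc(OCOC)c2[C@H]1/C=C(C)\CC(c1ccc(O[Si](C(C)C)(C(C)C)C(C)C)cc1OCOC)S(=O)(=O)c1ccc(C)cc1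
F7 | step 20 | {(1R,2S,6S)-2-[3-(1-ethoxyethenyl)-2,6-bis(methoxymethoxy)phenyl]-6-[2,4-bis(methoxymethoxy)phenyl]-4-methylcyclohex-3-en-1-yl}[3,5-bis(methoxymethoxy)-4-(3-methylbut-2-en-1-yl)phenyl]methanone | CC(C)=CCc1c(OCOC)cc(C(=O)[C@H]2[C@@H](c3c(OCOC)ccc(C(=C)OCC)c3OCOC)C=C(C)C[C@@H]2c2ccc(OCOC)cc2OCOC)cc1OCOC
F8 | step 20 | 1-{3-[(1S,5S,6R)-6-[3,5-bis(methoxymethoxy)-4-(3-methylbut-2-en-1-yl)benzoyl]-5-[2,4-bis(methoxymethoxy)phenyl]-3-methylcyclohex-2-en-1-yl]-2,4-bis(methoxymethoxy)phenyl}ethan-1-one | CC(C)=CCc1c(OCOC)cc(C(=O)[C@H]2[C@@H](c3c(OCOC)ccc(C(C)=O)c3OCOC)C=C(C)C[C@@H]2c2ccc(OCOC)cc2OCOC)cc1OCOC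
F9 | step 20 | (2E)-1-{3-[(1S,5S,6R)-6-[3,5-bis(methoxymethoxy)-4-(3-methylbut-2-en-1-yl)benzoyl]-5-[2,4-bis(methoxymethoxy)phenyl]-3-methylcyclohex-2-en-1-yl]-2,4-bis(methoxymethoxy)phenyl}-3-[4-(methoxymethoxy)phenyl]prop-2-en-1-one | CC(C)=CCc1c(OCOC)cc(C(=O)[C@H]2[C@@H](c3c(OCOC)ccc(C(=O)/C=C/c4ccc(OCOC)cc4)c3OCOC)C=C(C)C[C@@H]2c2ccc(OCOC)cc2OCOC)cc1OCOC
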